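**Retrosynthetic overview**
1. C8–C9 is formed in the penultimate step: Negishi sp2–sp3 coupling of the (E)-C8 iodide of the complete 1,2-dioxane methyl ester with (S)-2-ethylhex-3-enylzinc iodide, then ester hydrolysis.
2. Enabling feature: the C7=C8(Et) alkene is exocyclic to the fully substituted ring carbon C6 of the O1–O2–C3–C4–C5–C6 dioxane, so a 6-butynyl precursor hydrometalates only at C8, the C8–metal centre has no β-oxygen, and the O–O bond is insulated from it.
3. The dioxane (the only ring) is closed by 6-exo oxa-Michael addition (O2–C3) of a C6 methoxy hydroperoxide made by ozonolysis in MeOH; C6–C7 follows by axial alkynylation of the cyclic peroxycarbenium ion.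
4. Stereo relay: C4 (Evans alkylation) controls C3 (3,4-trans) and C6 (alkynyl axial, trans to the C4 ethyl); 7E comes from syn-hydrozirconation/iodination.
5. Side chain: catalytic Et2Zn addition to (E)-pent-2-enal, Johnson–Claisen chirality transfer to C10 with the 11E alkene, Barton iododecarboxylation to the C9 iodide.

Key step: step 14

Remark: locants of the target (acid carbon C1, ring O1–O2–C3–C4–C5–C6, side chain C7–C14) are used for all intermediates; the C6 methoxy peroxyketal is carried as a mixture of C6 epimers, since both ionise to one cation.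

**Step 1**
Reactants: 1 (E)-pent-2-enal
Product: 2 (R,E)-hept-4-en-3-ol
Conditions: Et2Zn (1.5 equiv), (2R)-3-exo-(dimethylamino)isoborneol (3 mol%), toluene, 0 °C; then aq. NH4Cl/1 M HCl
Reagents that add atoms: diethylzinc CC[Zn]CC
Why: Amino-alcohol-catalysed enantioselective 1,2-addition of a dialkylzinc to an enal (Noyori type), in which the chiral zinc aminoalkoxide should deliver ethyl to the Re face of the aldehyde and so set the carbinol centre as R.

**Step 2**
Reactants: 2 (R,E)-hept-4-en-3-ol
Product: 3 ethyl (R,E)-3-ethylhept-4-enoate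
Conditions: MeC(OEt)3 (6 equiv), EtCO2H (cat.), 140 °C, EtOH distilled off
Reagents that add atoms: triethyl orthoacetate CC(OCC)(OCC)OCC
Why: Johnson–Claisen [3,3] rearrangement through a chair transition state with the carbinol ethyl group equatorial, so that suprafacial 1,3-chirality transfer sets C10 as R and the new alkene as 11E.

**Step 3**
Reactants: 3 ethyl (R,E)-3-ethylhept-4-enoate
Product: 4 (R,E)-3-ethylhept-4-enoic acid
Conditions: LiOH·H2O, THF/MeOH/H2O, 23 °C; then 1 M HCl
Reagents that add atoms: lithium hydroxide [Li+].[OH-]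
Why: Ester saponification; the stereocenter is β to the carbonyl and cannot epimerise.

**Step 4**
Reactants: 4 (R,E)-3-ethylhept-4-enoic acid
Product: 7 (S,E)-5-(iodomethyl)hept-3-ene, via acid chloride 5 (not isolated), via Barton ester 6 (not isolated)
Conditions: (COCl)2, DMF (cat.), CH2Cl2, 0 → 23 °C; evaporate; then sodium 2-thioxopyridin-1(2H)-olate, 4-(dimethylamino)pyridine (cat.), CHI3, PhH, 80 °C, tungsten lamp
Reagents that add atoms: iodoform IC(I)I (iodine of 7); oxalyl chloride O=C(Cl)C(=O)Cl (chlorine of 5); sodium 2-thioxopyridin-1(2H)-olate [Na+].[O-]N1C=CC=CC1=S (thiohydroxamate part of 6)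
Why: Barton decarboxylative iodination (radical chain): the primary C9 radical should be trapped by iodoform faster than it cyclises or undergoes a 1,2-vinyl shift, and the C10 stereocenter is not part of the radical centre (the descriptor changes to S only through the priority of CH2I).

**Step 5**
Reactants: 8 2-ethylacrolein (2-methylidenebutanal)
Product: 9 2-methylidenebutan-1-ol
Conditions: NaBH4, CeCl3·7H2O, MeOH, 0 °C; then 1 M HCl
Reagents that add atoms: none
Why: Luche 1,2-reduction of an enal, which avoids conjugate reduction.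

**Step 6**
Reactants: 9 2-methylidenebutan-1-ol
Product: 10 2-(bromomethyl)but-1-ene
Conditions: PBr3 (0.4 equiv), Et2O, 0 °C
Reagents that add atoms: phosphorus tribromide BrP(Br)Br
Why: Conversion of a primary allylic alcohol into the bromide; direct and allylic substitution give the same product because the allyl unit is symmetric.

**Step 7**
Reactants: 11 (S)-4-benzyl-3-butanoyloxazolidin-2-one; 10 2-(bromomethyl)but-1-ene
Product: 13 (S)-4-benzyl-3-[(R)-2-ethyl-4-methylidenehexanoyl]oxazolidin-2-one, via sodium enolate 12 (not isolated)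
Conditions: 11, NaN(SiMe3)2, THF, −78 °C; then 10, −78 → −40 °C
Reagents that add atoms: sodium bis(trimethylsilyl)amide C[Si](C)(C)[N-][Si](C)(C)C.[Na+] (sodium of 12 only)
Why: Evans asymmetric alkylation: the chelated Z-enolate is alkylated on the face opposite the benzyl group, which sets C4 as R.

**Step 8**
Reactants: 13 (S)-4-benzyl-3-[(R)-2-ethyl-4-methylidenehexanoyl]oxazolidin-2-one
Product: 14 (R)-2-ethyl-4-methylidenehexan-1-ol
Conditions: LiBH4, MeOH (1 equiv), Et2O, 0 °C; then aq. NH4Cl/1 M HCl
Reagents that add atoms: none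
Why: Reductive cleavage of the acyl oxazolidinone with LiBH4, which should not epimerise C4 and releases the auxiliary for recovery.

**Step 9**
Reactants: 14 (R)-2-ethyl-4-methylidenehexan-1-ol
Product: 16 methyl (R,E)-4-ethyl-6-methylideneoct-2-enoate, via aldehyde 15 (not isolated)
Conditions: Dess–Martin periodinane, CH2Cl2, 0 → 23 °C; then Ph3P=CHCO2Me (2.5 equiv), 23 °C
Reagents that add atoms: methyl (triphenylphosphoranylidene)acetate COC(=O)C=P(c1ccccc1)(c1ccccc1)c1ccccc1
Why: One-pot Dess–Martin oxidation and Wittig olefination with a stabilised ylide, which should be E-selective and spares the α-branched aldehyde from isolation and epimerisation.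

**Step 10**
Reactants: 16 methyl (R,E)-4-ethyl-6-methylideneoct-2-enoate
Product: 18 methyl 2-[(3S,4R)-4,6-diethyl-6-methoxy-1,2-dioxan-3-yl]acetate (both C6 epimers), via methoxy hydroperoxide 17 (not isolated)
Conditions: O3/O2, CH2Cl2/MeOH (4:1), −78 °C (Sudan Red 7B end point), N2 purge; concentrate below 20 °C; then Et2NH (0.5 equiv), CF3CH2OH, 23 °C
Reagents that add atoms: ozone [O-][O+]=O; methanol CO
Why: Chemoselective ozonolysis of the electron-rich 1,1-disubstituted alkene in MeOH traps the ketone oxide as the C6 methoxy hydroperoxide, and amine-catalysed 6-exo oxa-Michael addition (a known route to 6-methoxy-1,2-dioxane-3-acetates) closes the ring through a chair transition state with the C4 ethyl group and the enoate both equatorial, which should give the 3,4-trans (3S) isomer, also favoured at equilibrium.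

**Step 11**
Reactants: 19 but-1-yne
Product: 21 tributyl(but-1-yn-1-yl)stannane, via lithium butynide 20 (not isolated)
Conditions: n-BuLi, THF, −78 °C; then Bu3SnCl, −78 → 0 °C
Reagents that add atoms: n-butyllithium [Li]CCCC (lithium of 20 only); tributyltin chloride CCCC[Sn](Cl)(CCCC)CCCC
Why: Deprotonation of a terminal alkyne and stannylation of the acetylide.

**Step 12**
Reactants: 18 methyl 2-[(3S,4R)-4,6-diethyl-6-methoxy-1,2-dioxan-3-yl]acetate; 21 tributyl(but-1-yn-1-yl)stannane
Product: 22 methyl 2-[(3S,4R,6S)-6-(but-1-yn-1-yl)-4,6-diethyl-1,2-dioxan-3-yl]acetate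
Conditions: Me3SiOTf (1.2 equiv), 21 (2 equiv), CH2Cl2, −78 °C; aq. NaHCO3
Reagents that add atoms: none
Why: Proposed new method: Me3SiOTf should ionise the exocyclic methoxy group of either C6 epimer to the cyclic peroxycarbenium ion, whose half-chair holds the C3 and C4 substituents pseudo-equatorial; the alkynylstannane attacks C6 through its tin-bearing carbon (β-stannyl vinyl cation, then loss of the stannyl group) along the axial trajectory that leads to a chair, which places the butynyl group axial and trans to the C4 ethyl group and leaves the C6 ethyl group equatorial (6S); the closest known reaction types are the Lewis acid mediated allylsilane and enol silane substitutions of 1,2-dioxane and 1,2-dioxolane peroxyketals and the axial addition of alkynylstannanes to pyranyl oxocarbenium ions.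

**Step 13**
Reactants: 22 methyl 2-[(3S,4R,6S)-6-(but-1-yn-1-yl)-4,6-diethyl-1,2-dioxan-3-yl]acetate
Product: 24 methyl 2-[(3S,4R,6S)-4,6-diethyl-6-[(E)-2-iodobut-1-en-1-yl]-1,2-dioxan-3-yl]acetate, via alkenylzirconocene chloride 23 (not isolated)
Conditions: Cp2Zr(H)Cl (1.3 equiv), CH2Cl2, 0 → 23 °C, dark; then I2, 0 °C; aq. Na2S2O3
Reagents that add atoms: zirconocene chloride hydride [H][Zr](Cl)(C1C=CC=C1)C1C=CC=C1 (zirconocene chloride unit of 23 only); iodine II
Why: Hydrozirconation–iodination: syn addition of Zr–H puts zirconium on C8, the alkyne carbon remote from the fully substituted C6, and iodinolysis with retention should give the E iodide (iodine trans to C6); alkyne insertion is expected to outpace attack on the hindered O–O bond and the ester at this temperature.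

**Step 14**
Reactants: 7 (S,E)-5-(iodomethyl)hept-3-ene; 24 methyl 2-[(3S,4R,6S)-4,6-diethyl-6-[(E)-2-iodobut-1-en-1-yl]-1,2-dioxan-3-yl]acetate
Product: 26 methyl 2-[(3S,4R,6S)-4,6-diethyl-6-[(1E,4R,5E)-2,4-diethylocta-1,5-dien-1-yl]-1,2-dioxan-3-yl]acetate, via alkylzinc iodide 25 (not isolated)
Conditions: 7, Zn dust (activated with BrCH2CH2Br and Me3SiCl), LiCl, THF, 40 °C; then 24, PdCl2(dppf) (5 mol%; dppf = 1,1'-bis(diphenylphosphino)ferrocene), THF/NMP, 23 → 40 °C
Reagents that add atoms: zinc [Zn] (zinc of 25 only)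
Why: Zerovalent palladium (formed from PdCl2(dppf) and the organozinc) inserts into the C8–I bond of 24 with retention, the primary alkylzinc iodide 25 transmetalates, and reductive elimination forms C8–C9; the wide bite angle of dppf speeds reductive elimination over β-hydride elimination from the alkyl–palladium. The closest known reaction type is the Negishi coupling of alkylzinc halides with alkenyl iodides, and palladium-catalysed cross-couplings of alkenyl iodides that carry dialkyl peroxides are known. No ring is closed in this step. No stereocenter is created: the 7E geometry is transferred from 24 with retention, C10 lies β to zinc and is configurationally inert, and C3, C4 and C6 are spectators. The step needs chemoselectivity for C–I over the O–O bond and the ester and freedom from elimination at the alkenyl–palladium; the substrate secures both because C6 is fully substituted (no β-oxygen and no allylic C–H on the ring side of the metal-bearing alkene), the O–O bond is three bonds away from C8 and shielded by the quaternary C6, and methyl esters are inert to alkylzinc halides.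

**Step 15**
Reactants: 26 methyl 2-[(3S,4R,6S)-4,6-diethyl-6-[(1E,4R,5E)-2,4-diethylocta-1,5-dien-1-yl]-1,2-dioxan-3-yl]acetate
Product: 27 2-[(3S,4R,6S)-4,6-diethyl-6-[(1E,4R,5E)-2,4-diethylocta-1,5-dien-1-yl]-1,2-dioxan-3-yl]acetic acid
Conditions: LiOH·H2O, THF/H2O, 0 → 23 °C; then 1 M HCl, 0 °C
Reagents that add atoms: lithium hydroxide [Li+].[OH-]
Why: Mild saponification of the methyl ester, a transformation that dialkyl peroxides of this 1,2-dioxane-3-acetate class tolerate; any reversible ring opening would return the favoured 3,4-trans isomer.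

**Compound list**
1 | (E)-pent-2-enal | CC/C=C/C=O | starting material
2 | (R,E)-hept-4-en-3-ol | CC[C@@H](O)/C=C/CC | intermediate
3 | ethyl (R,E)-3-ethylhept-4-enoate | CC/C=C/[C@H](CC)CC(=O)OCC | intermediate
4 | (R,E)-3-ethylhept-4-enoic acid | CC/C=C/[C@H](CC)CC(=O)O | intermediate
5 | (R,E)-3-ethylhept-4-enoyl chloride | CC/C=C/[C@H](CC)CC(=O)Cl | intermediate
6 | 2-thioxopyridin-1(2H)-yl (R,E)-3-ethylhept-4-enoate | CC/C=C/[C@H](CC)CC(=O)ON1C=CC=CC1=S | intermediate
7 | (S,E)-5-(iodomethyl)hept-3-ene | CC/C=C/[C@H](CC)CI | intermediate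
8 | 2-ethylacrolein (2-methylidenebutanal) | CCC(=C)C=O | starting material
9 | 2-methylidenebutan-1-ol | CCC(=C)CO | intermediate
10 | 2-(bromomethyl)but-1-ene | CCC(=C)CBr | intermediate
11 | (S)-4-benzyl-3-butanoyloxazolidin-2-one | CCCC(=O)N1[C@@H](Cc2ccccc2)COC1=O | starting material
12 | sodium (Z)-enolate of 11 | CC/C=C(\[O-])N1[C@@H](Cc2ccccc2)COC1=O.[Na+] | intermediate
13 | (S)-4-benzyl-3-[(R)-2-ethyl-4-methylidenehexanoyl]oxazolidin-2-one | CC[C@H](CC(=C)CC)C(=O)N1[C@@H](Cc2ccccc2)COC1=O | intermediate
14 | (R)-2-ethyl-4-methylidenehexan-1-ol | CC[C@H](CC(=C)CC)CO | intermediate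
15 | (R)-2-ethyl-4-methylidenehexanal | CC[C@H](CC(=C)CC)C=O | intermediate
16 | methyl (R,E)-4-ethyl-6-methylideneoct-2-enoate | CC[C@H](CC(=C)CC)/C=C/C(=O)OC | intermediate
17 | methyl (2E,4R)-4-ethyl-6-hydroperoxy-6-methoxyoct-2-enoate (both C6 epimers) | CC[C@H](CC(CC)(OC)OO)/C=C/C(=O)OC | intermediate
18 | methyl 2-[(3S,4R)-4,6-diethyl-6-methoxy-1,2-dioxan-3-yl]acetate (both C6 epimers) | CCC1(OC)C[C@@H](CC)[C@H](CC(=O)OC)OO1 | intermediate
19 | but-1-yne | CCC#C | starting material
20 | lithium but-1-yn-1-ide | CCC#[C-].[Li+] | intermediate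
21 | tributyl(but-1-yn-1-yl)stannane | CCC#C[Sn](CCCC)(CCCC)CCCC | intermediate
22 | methyl 2-[(3S,4R,6S)-6-(but-1-yn-1-yl)-4,6-diethyl-1,2-dioxan-3-yl]acetate | CCC#C[C@]1(CC)C[C@@H](CC)[C@H](CC(=O)OC)OO1 | intermediate
23 | methyl 2-[(3S,4R,6S)-6-[(E)-2-(chlorozirconocenyl)but-1-en-1-yl]-4,6-diethyl-1,2-dioxan-3-yl]acetate | CC/C(=C\[C@]1(CC)C[C@@H](CC)[C@H](CC(=O)OC)OO1)[Zr](Cl)(C1C=CC=C1)C1C=CC=C1 | intermediate
24 | methyl 2-[(3S,4R,6S)-4,6-diethyl-6-[(E)-2-iodobut-1-en-1-yl]-1,2-dioxan-3-yl]acetate | CC/C(I)=C\[C@]1(CC)C[C@@H](CC)[C@H](CC(=O)OC)OO1 | intermediate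
25 | [(S,E)-2-ethylhex-3-en-1-yl]zinc iodide | CC/C=C/[C@H](CC)C[Zn]I | intermediate
26 | methyl 2-[(3S,4R,6S)-4,6-diethyl-6-[(1E,4R,5E)-2,4-diethylocta-1,5-dien-1-yl]-1,2-dioxan-3-yl]acetate | CC/C=C/[C@H](CC)C/C(=C/[C@]1(CC)C[C@@H](CC)[C@H](CC(=O)OC)OO1)CC | intermediate
27 | 2-[(3S,4R,6S)-4,6-diethyl-6-[(1E,4R,5E)-2,4-diethylocta-1,5-dien-1-yl]-1,2-dioxan-3-yl]acetic acid | CC/C=C/[C@H](CC)C/C(=C/[C@]1(CC)C[C@@H](CC)[C@H](CC(=O)O)OO1)CC | target

**Step count**
Total step count: 15.
Longest linear sequence: 10 steps (8 → 27 through steps 5, 6, 7, 8, 9, 10, 12, 13, 14, 15).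

**Steps most likely to fail**

Step 12 (Proposed new method). After ionisation of the peroxyketal, heterolytic O–O fragmentation or proton loss from the cation may outrun C–C bond formation, tin–silicon exchange may consume the nucleophile, or attack may occur on both faces of C6. The fallback uses known chemistry, sets out from 16 and returns at 22. Ozonolysis of the 1,1-disubstituted alkene of 16 in CH2Cl2 at −78 °C with Me2S work-up should give methyl (R,E)-4-ethyl-6-oxooct-2-enoate F1. Lithium butynide 20 (THF, −78 °C) adds to the ketone to give methyl (2E,4R)-4,6-diethyl-6-hydroxydec-2-en-7-ynoate F2 as both C6 epimers. Acid-catalysed perhydrolysis at the tertiary propargylic carbon (50% H2O2, H2SO4 cat., 0 °C) gives methyl (2E,4R)-4,6-diethyl-6-hydroperoxydec-2-en-7-ynoate F3. Et2NH in CF3CH2OH then closes the ring by oxa-Michael addition to give 22 together with its C6 epimer, methyl 2-[(3S,4R,6R)-6-(but-1-yn-1-yl)-4,6-diethyl-1,2-dioxan-3-yl]acetate F4, which has to be removed by chromatography. This path gives up the stereocontrol at C6.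

Step 13. Hydride transfer from zirconium to the O–O bond or to the ester may compete with alkyne insertion, and regiocontrol of the insertion may be incomplete. The fallback sets out from 22 and returns at 24; it replaces the early-metal hydride by a palladium-catalysed tin hydride addition, a reagent class known to coexist with dialkyl peroxides. Syn-hydrostannation of 22 (Bu3SnH, PdCl2(PPh3)2 cat., THF, 0 °C), with tin going to the less hindered C8, should give methyl 2-[(3S,4R,6S)-4,6-diethyl-6-[(E)-2-(tributylstannyl)but-1-en-1-yl]-1,2-dioxan-3-yl]acetate F5. Iododestannylation (I2, CH2Cl2, 0 °C) with retention then gives 24.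

Step 14 (key step). Transmetalation at the α-branched alkenyl–palladium may be slow, which would open the way to β-hydride elimination of the alkyl group, reduction of the iodide, or attack of zerovalent palladium on the O–O bond. The fallback sets out from 7 and returns at 26; it replaces the zinc reagent by a boron ate complex (B-alkyl Suzuki–Miyaura coupling). Iodine–lithium exchange on 7 (t-BuLi, Et2O, −78 °C) gives [(S,E)-2-ethylhex-3-en-1-yl]lithium F6, which is trapped with B-methoxy-9-borabicyclo[3.3.1]nonane to give lithium [(S,E)-2-ethylhex-3-en-1-yl](methoxy)-9-borabicyclo[3.3.1]nonan-9-uide F7. This ate complex is coupled with 24 (PdCl2(dppf), AsPh3, aq. Cs2CO3, DMF, 23 °C) to give 26.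

**Further compounds**
F1 | step 12 | methyl (R,E)-4-ethyl-6-oxooct-2-enoate | CC[C@H](CC(=O)CC)/C=C/C(=O)OC
F2 | step 12 | methyl (2E,4R)-4,6-diethyl-6-hydroxydec-2-en-7-ynoate (both C6 epimers) | CC[C@H](CC(O)(CC)C#CCC)/C=C/C(=O)OC
F3 | step 12 | methyl (2E,4R)-4,6-diethyl-6-hydroperoxydec-2-en-7-ynoate (both C6 epimers) | CC[C@H](CC(OO)(CC)C#CCC)/C=C/C(=O)OC
F4 | step 12 | methyl 2-[(3S,4R,6R)-6-(but-1-yn-1-yl)-4,6-diethyl-1,2-dioxan-3-yl]acetate | CCC#C[C@@]1(CC)C[C@@H](CC)[C@H](CC(=O)OC)OO1
F5 | step 13 | methyl 2-[(3S,4R,6S)-4,6-diethyl-6-[(E)-2-(tributylstannyl)but-1-en-1-yl]-1,2-dioxan-3-yl]acetate | CC/C(=C\[C@]1(CC)C[C@@H](CC)[C@H](CC(=O)OC)OO1)[Sn](CCCC)(CCCC)CCCC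
F6 | step 14 | [(S,E)-2-ethylhex-3-en-1-yl]lithium | CC/C=C/[C@H](CC)C[Li]
F7 | step 14 | lithium [(S,E)-2-ethylhex-3-en-1-yl](methoxy)-9-borabicyclo[3.3.1]nonan-9-uide | CC/C=C/[C@H](CC)C[B-]1(OC)C2CCCC1CCC2.[Li+]
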